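# Total synthesis proposal for CNP0130221.1 (compound 33)

## Structural features

Germacrane numbering is used: C1–C10 are the ring carbons, C11–C13 the lactone carbons, C14 the methyl on C10, and C15 the hydroxymethyl carbon on C4.

The target is a cyclodecane fused at C6–C7 to an α-methylene-γ-butyrolactone (O–C6, C7–C11(=C13H2)–C12=O). H6 and H7 are cis, so the lactone is cis-fused. The ring carries a C3 ketone conjugated with a trisubstituted C4=C5 alkene that is cis inside the ring (4Z) and bears C15H2OH. It also carries a tertiary carbinol C10(OH)(C14H3) and an (R)-2-methylbutanoate on C8.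

C6, C7 and C8 are contiguous (6S,7R,8R), with O6, C11 and O8 on one face. C10 (R) is 1,3-syn to O8 and remote from C6/C7. The fifth centre lies in the acyl chain.

Several groups are fragile:
- The exocyclic enoate is a Michael acceptor.
- The enone carries a γ-acyloxy group.
- Any C8 carbonyl is β to both O6 and O10.
- The C10–OH/C3=O pair can form a hemiketal.
- The 6,12-lactone can migrate to O8.

The real difficulty is the ten-membered carbocycle with its Z-enone, together with the relation of C10 to the C6–C8 triad.

The key step exploits the way the ring splits into two arcs. The six-carbon arc C4–C3–C2–C1–C10–C9 is a 4-hydroxy-4-methylcyclohexenone once C4 and C9 are joined. The four-carbon arc C5–C6–C7–C8 is a lactone-fused cyclobutene once C5 and C8 are joined. The arcs meet only at C4–C5 and C8–C9, and the 1,3-related O8 and O10 can hold them together through one silicon atom.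

## Logic of the disconnections

**33 ⇒ 32 ⇒ 31.** No ring bond is cut. The O15–Si bond is restored, and the C11=C13 π bond is replaced by C11–H and C13–OBz. The Michael acceptor and the free primary alcohol therefore appear last, so all earlier steps may use light, heat, hydride and nucleophilic catalysts. The forward elimination must be mild enough to spare the C8 ester and the exocyclic position of the alkene.

**31 ⇒ 29 + 30.** The O8–acyl bond is cut. This removes one stereocentre and leaves a diol in which only O8 is secondary. The forward step must acylate O8 without scrambling the α-centre of 30.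

**29 ⇒ 27 ⇒ 26.** The C8–H bond is removed (C8 becomes a ketone), and the ketone and O10 are then tied into a cyclic silyl enol ether. C8 is thereby reduced to a trigonal carbon whose configuration is returned later from C10. The forward reduction must be directed by O10 (1,3-syn) and must spare the C3 enone.

**26 ⇒ 25.** Read backwards, two cross-ring bonds, C4–C9 and C5–C8, are drawn in. The ten-membered ring collapses to a cyclohexanone and two cyclobutanes (a 6-4-4 array holding a bicyclo[2.2.0]hexane). The gain is that no medium ring has to be closed at all. The demand is that the forward thermal cleavage breaks exactly these two bonds and leaves C4=C5 cis in the ring.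

**25 ⇒ 24 (key).** C4–C5 and C8–C9 are cut, which are the only bonds between the two arcs. What remains is a cyclohexenone and a cyclobutene held by O10–Si–O8. This is the largest simplification of the plan: C10 on one ring, and C6, C7 on the other, are already in place. The forward step must join C9 to C8 and C4 to C5, and not the reverse.

**24 ⇒ 9 + 22.** The two Si–O bonds are cut, giving two small enantiopure rings of similar size, so the route is convergent. The forward step must enolise 22 towards C5 and must not expel the lactone oxygen or the benzoate.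

**9 ⇒ 8 ⇒ 7 ⇒ 6 ⇒ 3 + 4, 3 ⇒ 1.** C4=C9 is cut (ring-closing metathesis), then C3–C4 (vinyl-metal addition), then the C3 aldehyde is traced to an alkene. C10 comes unchanged from the chiral pool. The only demand is chemoselective cleavage of one of the two alkenes of 1.

**22 ⇒ 21 ⇒ 20 ⇒ 19.** C12=O and the benzoate carbonyl are returned to CH2 groups. C5–C6 and C7–C8 are then cut (ketene cycloaddition). A five-membered enol ether with one stereocentre (C11) remains. That centre must steer the ketene to the opposite face and so set C6 and C7.

**19 ⇒ 17 ⇒ 15 ⇒ 14 ⇒ 12 ⇒ 10 + 11.** The C6–O bond (lactol) and the C11–C13 bond (auxiliary-controlled alkylation) are cut. C11 is a sacrificial centre. It is set reliably, relays its information to C6/C7, and is destroyed when C11=C13 is made.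

## Other disconnections considered

Alternative 1: This is the first that comes to mind. Cut C6–C7 and close the ring by an intramolecular Nozaki–Hiyama–Kishi or Barbier allylation of the open-chain aldehyde/2-(bromomethyl)enoate A1, with lactonisation of the resulting alkoxide.
- A ten-membered ring would have to be closed directly against transannular strain.
- The Z-4-oxo-enal end of A1 is prone to Z/E isomerisation and to cyclisation on its own ketone.
- The allyl-metal must distinguish the aldehyde from the C3 ketone.
- The C6/C7 relation (cis-lactone) would depend on an unpredictable macrocyclic transition state.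
- All five stereocentres would also have to be built on an open chain, which is longer than carrying them on small rings.

Alternative 2: Cut C4=C5 and close it by ring-closing metathesis of triene A2.
- The alkene to be made is trisubstituted, electron-poor and must be Z in a strained ring.
- The catalyst would load first on the vinyl group and then face a 1,1-disubstituted enone.
- The α-methylene lactone is a competing partner.
- Oligomerisation and lack of control over geometry are the mechanistic expectation, so the hard problem is postponed to the last C–C bond.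

Alternative 3: Cut C6–C7 in the ring-contraction sense, by [2,3]-Wittig rearrangement of the 13-membered bis-allylic ether A3. This would form C6–C7, the C6 hydroxyl and C11=C13 at once. The idea is attractive, but several points count against it.
- A macrocyclisation is still needed first.
- The strong base forces the C3 ketone and both esters to be masked, and C12 to be carried at the alcohol level.
- Deprotonation must occur at C6 and not at C13.
- The syn/anti outcome again rests on a macrocyclic transition state.

The chosen plan needs no macrocyclisation and derives C6/C7 from a rigid bicycle.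

Key step: step 15

Assumption: 33 is planned as the open C3-keto/C10-hydroxy form that the SMILES shows; in solution it may equilibrate with its 3,10-hemiketal.
Assumption: (R)-linalool and (R)-2-methylbutanoic acid are bought in high enantiomeric purity.

## Steps

Step 1
Reactants: 1 (R)-linalool
Product: 3 (5R)-5-ethenyl-5-methyloxolan-2-ol (anomer mixture), via hydroxy aldehyde 2 (not isolated)
Conditions: O3 (1 equiv, Sudan Red 7B end point), CH2Cl2, −78 °C; Me2S, −78 °C → rt
Reagents that add atoms: ozone, [O-][O+]=O
Why: Chemoselective ozonolysis: the electron-rich trisubstituted alkene should react much faster than the vinyl group next to the carbinol, and the C3 aldehyde closes on O10 to the lactol. C10 (R) comes from the chiral pool and is not touched.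

Step 2
Reactants: 3 (5R)-5-ethenyl-5-methyloxolan-2-ol; 4 2-bromoprop-2-en-1-ol
Product: 6 (6R)-6-methyl-2-methylideneoct-7-ene-1,3,6-triol (C3 epimers), via dilithio allyl alkoxide 5 (not isolated)
Conditions: 4 (2.2 equiv), t-BuLi (6.6 equiv), Et2O, −78 → 0 °C; then 3, 0 °C → rt; aq NH4Cl
Reagents that add atoms: none
Why: Bromine–lithium exchange on the lithium alkoxide gives a vinyl-lithium that carries no silyl group and so cannot undergo silyl migration; one equivalent opens the lactol by deprotonation and a second adds to the freed aldehyde (C3–C4 bond). The new C3 carbinol centre is irrelevant because step 5 oxidises it.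

Step 3
Reactants: 6 (6R)-6-methyl-2-methylideneoct-7-ene-1,3,6-triol
Product: 7 1-O-tert-butyldiphenylsilyl ether of 6 (O15 protected; C3 epimers)
Conditions: TBDPSCl (1.05 equiv), imidazole, CH2Cl2, 0 °C
Reagents that add atoms: tert-butyl(chloro)diphenylsilane, CC(C)(C)[Si](Cl)(c1ccccc1)c1ccccc1
Why: Sterically governed silylation: the bulky chlorosilane should take the primary allylic hydroxyl and leave the secondary and tertiary ones.

Step 4
Reactants: 7 1-O-TBDPS triol
Product: 8 (1R)-3-(tert-butyldiphenylsilyloxymethyl)-1-methylcyclohex-2-ene-1,4-diol (C3 epimers in target numbering)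
Conditions: second-generation Grubbs catalyst RuCl2(=CHPh)(PCy3)(H2IMes) (5 mol %), CH2Cl2 (10 mM), reflux
Reagents that add atoms: none
Why: Ring-closing metathesis to an unstrained six-membered ring (C4=C9): the catalyst loads on the vinyl group, whose free tertiary allylic hydroxyl is known to help, and closes on the 1,1-disubstituted alkene with loss of ethene.

Step 5
Reactants: 8 cyclohexenediol
Product: 9 (4R)-2-(tert-butyldiphenylsilyloxymethyl)-4-hydroxy-4-methylcyclohex-2-en-1-one
Conditions: MnO2 (excess), CH2Cl2, rt
Reagents that add atoms: none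
Why: Selective oxidation of the secondary allylic alcohol; both C3 epimers converge on one enone and the tertiary C10–OH cannot be oxidised.

Step 6
Reactants: 10 (S)-4-benzyl-1,3-oxazolidin-2-one; 11 pent-4-enoyl chloride
Product: 12 (4S)-4-benzyl-3-(pent-4-enoyl)-1,3-oxazolidin-2-one
Conditions: Et3N, DMAP (cat.), CH2Cl2, 0 °C → rt
Reagents that add atoms: none
Why: Standard N-acylation of the auxiliary under acyl-transfer catalysis.

Step 7
Reactants: 12 N-pentenoyl oxazolidinone
Product: 14 (4S)-4-benzyl-3-[(2R)-2-(benzyloxymethyl)pent-4-enoyl]-1,3-oxazolidin-2-one, via chlorotitanium enolate 13 (not isolated)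
Conditions: TiCl4, i-Pr2NEt, CH2Cl2, 0 °C; BnOCH2Cl, 0 °C
Reagents that add atoms: benzyl chloromethyl ether, ClCOCc1ccccc1
Why: Evans alkylation: the chelated Z-enolate is attacked by the oxocarbenium-type electrophile on the face away from the benzyl group, which forms C11–C13 and sets C11. This centre is sacrificial; it only has to steer step 11.

Step 8
Reactants: 14 alkylated imide
Product: 15 (2S)-2-(benzyloxymethyl)pent-4-en-1-ol
Conditions: LiBH4, MeOH (1 equiv), Et2O, 0 °C
Reagents that add atoms: none
Why: Reductive removal of the auxiliary (recovered) without epimerisation; the former acyl carbon becomes C12H2OH.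

Step 9
Reactants: 15 (2S)-2-(benzyloxymethyl)pent-4-en-1-ol
Product: 17 (4R)-4-(benzyloxymethyl)oxolan-2-ol (anomer mixture), via hydroxy aldehyde 16 (not isolated)
Conditions: O3, CH2Cl2, −78 °C; Me2S, −78 °C → rt
Reagents that add atoms: ozone, [O-][O+]=O
Why: Ozonolysis of the terminal alkene gives the C6 aldehyde, which closes on the C12 hydroxyl to a five-membered lactol.

Step 10
Reactants: 17 lactol
Product: 19 (3R)-3-(benzyloxymethyl)-2,3-dihydrofuran, via anomeric mesylate 18 (not isolated)
Conditions: MsCl, Et3N (excess), CH2Cl2, −40 °C → reflux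
Reagents that add atoms: none
Why: Lactol dehydration of the kind used for furanoid glycals: the anomeric sulfonate ionises and loses a C7 proton, the only β-hydrogens available, to give the C6=C7 enol ether.

Step 11
Reactants: 19 (3R)-3-(benzyloxymethyl)-2,3-dihydrofuran
Product: 20 (1R,4R,5S)-4-(benzyloxymethyl)-7,7-dichloro-2-oxabicyclo[3.2.0]heptan-6-one
Conditions: Cl3CCOCl, Zn–Cu, Et2O–DME, rt, slow addition
Reagents that add atoms: trichloroacetyl chloride, O=C(Cl)C(Cl)(Cl)Cl
Why: Dichloroketene–enol ether [2+2] cycloaddition: the nucleophilic C7 bonds to the ketene carbonyl carbon (C8) and the oxygen-bearing C6 to CCl2 (C5), suprafacially on the ring alkene, so the fusion is cis. Approach anti to the C11 side chain sets C6 and C7 in the configuration of the target.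

Step 12
Reactants: 20 dichlorocyclobutanone
Product: 21 (1S,4R,5S)-4-(benzyloxymethyl)-2-oxabicyclo[3.2.0]heptan-6-one
Conditions: Zn dust, AcOH, rt
Reagents that add atoms: none
Why: Standard reductive dechlorination of α,α-dichlorocyclobutanones; no stereocentre is involved.

Step 13
Reactants: 21 bicyclic ether ketone
Product: 22 [(1S,4R,5S)-3,6-dioxo-2-oxabicyclo[3.2.0]heptan-4-yl]methyl benzoate
Conditions: RuCl3·xH2O (5 mol %), NaIO4 (excess), EtOAc–MeCN–H2O, rt
Reagents that add atoms: sodium periodate (oxygen source by way of RuO4), [Na+].[O-]I(=O)(=O)=O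
Why: RuO4 oxidation of ethers at their CH2–O positions: the oxolane C12H2 becomes the γ-lactone carbonyl (the methine C6–H is much slower) and the benzyl ether becomes the benzoate. The benzoate is the leaving group wanted in step 20.

Step 14
Reactants: 9 hydroxy enone; 22 keto lactone benzoate
Product: 24 diisopropylsilylene bis-ether joining O10 of 9 to the C8 enol oxygen of 22 (C5=C8 cyclobutene), via alkoxysilyl triflate 23 (not isolated)
Conditions: i-Pr2Si(OTf)2, 2,6-lutidine, CH2Cl2, −78 °C; then 22, Et3N, −78 → 0 °C
Reagents that add atoms: diisopropylsilyl bis(trifluoromethanesulfonate), CC(C)[Si](OS(=O)(=O)C(F)(F)F)(OS(=O)(=O)C(F)(F)F)C(C)C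
Why: Temporary silicon connection: the hindered tertiary alcohol takes only one triflate, and the remaining silyl triflate with Et3N silylates the cyclobutanone by soft enolisation, so no free enolate exists to expel O6. Enolisation goes to C5H2 because a C7=C8 bond would put the cyclobutene alkene at the ring fusion.

Step 15
Reactants: 24 silicon-tethered enone–cyclobutene
Product: 25 pentacyclic cis-anti-cis photoadduct (new cyclobutane C4–C5–C8–C9 fused to the cyclohexanone at C4–C9, to the lactone-bearing cyclobutane at C5–C8 and to the dioxasilinane at C8–C9)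
Conditions: hν (365 nm LED, or Hg lamp through uranium glass), degassed CH2Cl2 (2 mM), −20 °C
Reagents that add atoms: none
Why: Enone–alkene [2+2] photocycloaddition, run intramolecularly across a temporary O–Si–O connection, the closest known type being the addition of cyclohexenones to silyloxycyclobutenes. Excitation of the C3=O/C4=C9 enone and intersystem crossing give the twisted triplet; bonding starts between the β-carbon C9 and the silyloxy-bearing C8 and is completed between C4 and C5 after spin inversion. Two rings close: the dioxasilinane C9–C10–O–Si–O–C8 in a 6-exo sense by the first bond, and the central cyclobutane by the second, which creates a bicyclo[2.2.0]hexane with the cyclobutane already present. The selectivity needed is regiochemical (C9 to C8, C4 to C5): the three-atom tether allows this straight mode, and it coincides with the innate head-to-tail preference that joins a donor-substituted alkene carbon to the enone β-carbon. C9 and C4 are controlled by the tether, which can deliver the cyclobutene only to the enone face that carries O10; C8 and C5 are controlled by the bicyclo[3.2.0]heptene, which is open only on its convex face, anti to the lactone. With 10R in 9 and the C6/C7 configuration of 22, a model shows that these two demands meet in the cis-anti-cis array, the least crowded one, so the case is matched. All ten ring carbons are now connected in the right order with C6, C7 and C10 untouched, and the four new centres are sacrificial because step 16 turns them into sp2 carbons. Light above 350 nm reaches only the enone chromophore, and the masked (benzoyloxymethyl) lactone offers no competing alkene.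

Step 16
Reactants: 25 pentacyclic photoadduct
Product: 26 8,10-O-diisopropylsilylene-bridged (4Z)-cyclodeca-4,8-dien-3-one 6,12-lactone (C8=C9 trans in the ten-membered ring; 13-OBz; 15-OTBDPS)
Conditions: o-xylene (2 mM), BHT (trace), silanised sealed tube, 150–170 °C
Reagents that add atoms: none
Why: Thermal cycloreversion of a bicyclo[2.2.0]hexane to a 1,5-diene (the second half of a photo-thermal olefin metathesis): the doubly strained, silyloxy-substituted C5–C8 bond gives way first and C4–C9 follows, so the six-membered ring and the two cyclobutanes merge into the cyclodeca-4,8-diene. C8=C9 must stay cis inside the dioxasiline and is therefore trans in the large ring, and the chair-like transition state typical of this reaction, which gives one trans and one cis ring alkene, then holds quaternary C10 equatorial and C3 axial and should give 4Z. Cleavage of C6–C7 instead, or a later Cope rearrangement, would have to open the γ-lactone into a nine-membered ring containing a trans alkene and is disfavoured.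

Step 17
Reactants: 26 silylene-bridged cyclodecadienone
Product: 27 10-hydroxy-3,8-dioxo (4Z)-cyclodecene 6,12-lactone (13-OBz; 15-OTBDPS)
Conditions: Et3N·3HF, MeCN–THF, 0 °C → rt
Reagents that add atoms: none
Why: Mildly acidic fluoride cleaves the enol silyl ether and the tertiary silyl ether of the tether far faster than the primary TBDPS ether; the enol tautomerises to the C8 ketone (C9H2). The medium is neither basic nor strongly acidic, which should protect C7–H, O6 and the tertiary carbinol.

Step 18
Reactants: 27 hydroxy diketone
Product: 29 (8R,10R)-8,10-diol (C3 enone and lactone retained), via diethylborinate 28 (not isolated)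
Conditions: Et2BOMe, THF–MeOH (4:1), −78 °C; NaBH4, −78 °C; AcOH; MeOH azeotrope
Reagents that add atoms: none
Why: Narasaka–Prasad reduction: boron ties O10 and the C8 carbonyl into a six-membered chelate with the two ring branches (C1, C7) equatorial, and axial hydride delivery gives the 1,3-syn diol, that is 8R from 10R. The activated chelated ketone should be reduced well before the hindered conjugated C3 ketone at −78 °C.

Step 19
Reactants: 29 diol; 30 (R)-2-methylbutanoic acid
Product: 31 8-O-[(2R)-2-methylbutanoyl] ester (10-OH free; 13-OBz; 15-OTBDPS)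
Conditions: DCC, DMAP (5 mol %), CH2Cl2, 0 °C
Reagents that add atoms: none
Why: Steglich esterification: only the secondary O8 can react, since O10 is tertiary and O15 is silylated. Low temperature and little DMAP keep the α-centre of the acid intact.

Step 20
Reactants: 31 ester
Product: 32 15-O-TBDPS ether of the target (α-methylene lactone in place)
Conditions: DBU (1.2 equiv), CH2Cl2, 0 °C
Reagents that add atoms: none
Why: E1cB loss of benzoate from the α-(acyloxymethyl) lactone creates C11=C13 and erases the sacrificial C11 centre (either C11 epimer would serve). Short contact at 0 °C should avoid migration of the alkene to C7=C11.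

Step 21
Reactants: 32 silyl ether
Product: 33 target CNP0130221.1 (4Z,6S,7R,8R,10R,2′R)
Conditions: HF·pyridine, pyridine, THF, 0 °C → rt
Reagents that add atoms: none
Why: Buffered acidic fluoride removes the TBDPS group without the basic conditions that would invite acyl migration, translactonisation or conjugate addition to the enoate.

## Compound list

1 | (R)-linalool | CC(C)=CCC[C@@](C)(O)C=C | starting material
2 | (4R)-4-hydroxy-4-methylhex-5-enal | O=CCC[C@@](C)(O)C=C | intermediate
3 | (5R)-5-ethenyl-5-methyloxolan-2-ol (anomers) | OC1CC[C@](C)(C=C)O1 | intermediate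
4 | 2-bromoprop-2-en-1-ol | C=C(Br)CO | starting material
5 | lithium 2-lithioprop-2-en-1-olate | [Li]OCC([Li])=C | intermediate
6 | (6R)-6-methyl-2-methylideneoct-7-ene-1,3,6-triol (C3 epimers) | C=C(CO)C(O)CC[C@@](C)(O)C=C | intermediate
7 | 1-O-TBDPS ether of 6 | C=C(CO[Si](c1ccccc1)(c1ccccc1)C(C)(C)C)C(O)CC[C@@](C)(O)C=C | intermediate
8 | (1R)-3-(TBDPS-oxymethyl)-1-methylcyclohex-2-ene-1,4-diol | OC1CC[C@@](C)(O)C=C1CO[Si](c1ccccc1)(c1ccccc1)C(C)(C)C | intermediate
9 | (4R)-2-(TBDPS-oxymethyl)-4-hydroxy-4-methylcyclohex-2-en-1-one | O=C1CC[C@@](C)(O)C=C1CO[Si](c1ccccc1)(c1ccccc1)C(C)(C)C | intermediate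
10 | (S)-4-benzyl-1,3-oxazolidin-2-one | O=C1N[C@@H](Cc2ccccc2)CO1 | starting material
11 | pent-4-enoyl chloride | C=CCCC(=O)Cl | starting material
12 | (4S)-4-benzyl-3-(pent-4-enoyl)-1,3-oxazolidin-2-one | C=CCCC(=O)N1[C@@H](Cc2ccccc2)COC1=O | intermediate
13 | trichlorotitanium Z-enolate of 12 | C=CC/C=C(\O[Ti](Cl)(Cl)Cl)N1[C@@H](Cc2ccccc2)COC1=O | intermediate
14 | (4S)-4-benzyl-3-[(2R)-2-(benzyloxymethyl)pent-4-enoyl]-1,3-oxazolidin-2-one | C=CC[C@H](COCc1ccccc1)C(=O)N1[C@@H](Cc2ccccc2)COC1=O | intermediate
15 | (2S)-2-(benzyloxymethyl)pent-4-en-1-ol | C=CC[C@H](COCc1ccccc1)CO | intermediate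
16 | (3S)-4-(benzyloxy)-3-(hydroxymethyl)butanal | O=CC[C@H](COCc1ccccc1)CO | intermediate
17 | (4R)-4-(benzyloxymethyl)oxolan-2-ol (anomers) | OC1C[C@H](COCc2ccccc2)CO1 | intermediate
18 | (4R)-4-(benzyloxymethyl)oxolan-2-yl methanesulfonate | CS(=O)(=O)OC1C[C@H](COCc2ccccc2)CO1 | intermediate
19 | (3R)-3-(benzyloxymethyl)-2,3-dihydrofuran | C1=C[C@H](COCc2ccccc2)CO1 | intermediate
20 | (1R,4R,5S)-4-(benzyloxymethyl)-7,7-dichloro-2-oxabicyclo[3.2.0]heptan-6-one | O=C1C(Cl)(Cl)[C@@H]2OC[C@@H](COCc3ccccc3)[C@H]12 | intermediate
21 | (1S,4R,5S)-4-(benzyloxymethyl)-2-oxabicyclo[3.2.0]heptan-6-one | O=C1C[C@@H]2OC[C@@H](COCc3ccccc3)[C@H]12 | intermediate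
22 | [(1S,4R,5S)-3,6-dioxo-2-oxabicyclo[3.2.0]heptan-4-yl]methyl benzoate | O=C1C[C@@H]2OC(=O)[C@@H](COC(=O)c3ccccc3)[C@H]12 | intermediate
23 | O10-diisopropyl(triflyloxy)silyl ether of 9 | O=C1CC[C@@](C)(O[Si](C(C)C)(C(C)C)OS(=O)(=O)C(F)(F)F)C=C1CO[Si](c1ccccc1)(c1ccccc1)C(C)(C)C | intermediate
24 | diisopropylsilylene bis-ether of 9 (O10) and the C5=C8 enol of 22 (O8) | O=C1CC[C@@](C)(O[Si](C(C)C)(C(C)C)OC2=C[C@@H]3OC(=O)[C@@H](COC(=O)c4ccccc4)[C@H]23)C=C1CO[Si](c1ccccc1)(c1ccccc1)C(C)(C)C | intermediate
25 | pentacyclic cis-anti-cis photoadduct (cyclobutane C4–C5–C8–C9) | O=C1CC[C@@](C)(O[Si]5(C(C)C)C(C)C)[C@@H]2[C@@]1(CO[Si](c1ccccc1)(c1ccccc1)C(C)(C)C)[C@@H]3[C@@]2(O5)[C@@H]4[C@H]3OC(=O)[C@H]4COC(=O)c1ccccc1 | intermediate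
26 | 8,10-O-diisopropylsilylene (4Z)-cyclodeca-4,8-dien-3-one 6,12-lactone, 13-OBz, 15-OTBDPS | O=C1O[C@H]2/C=C(/CO[Si](c3ccccc3)(c3ccccc3)C(C)(C)C)C(=O)CC[C@@](C)(O[Si]3(C(C)C)C(C)C)/C=C(O3)/[C@H]2[C@@H]1COC(=O)c1ccccc1 | intermediate
27 | 10-hydroxy-3,8-dioxo (4Z)-cyclodecene 6,12-lactone, 13-OBz, 15-OTBDPS | O=C1O[C@H]2/C=C(/CO[Si](c3ccccc3)(c3ccccc3)C(C)(C)C)C(=O)CC[C@@](C)(O)CC(=O)[C@H]2[C@@H]1COC(=O)c1ccccc1 | intermediate
28 | O10-diethylborinate of 27 | O=C1O[C@H]2/C=C(/CO[Si](c3ccccc3)(c3ccccc3)C(C)(C)C)C(=O)CC[C@@](C)(OB(CC)CC)CC(=O)[C@H]2[C@@H]1COC(=O)c1ccccc1 | intermediate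
29 | (8R,10R)-8,10-dihydroxy-3-oxo (4Z)-cyclodecene 6,12-lactone, 13-OBz, 15-OTBDPS | O=C1O[C@H]2/C=C(/CO[Si](c3ccccc3)(c3ccccc3)C(C)(C)C)C(=O)CC[C@@](C)(O)C[C@@H](O)[C@H]2[C@@H]1COC(=O)c1ccccc1 | intermediate
30 | (R)-2-methylbutanoic acid | CC[C@@H](C)C(=O)O | starting material
31 | 8-O-[(2R)-2-methylbutanoyl] derivative of 29 | O=C1O[C@H]2/C=C(/CO[Si](c3ccccc3)(c3ccccc3)C(C)(C)C)C(=O)CC[C@@](C)(O)C[C@@H](OC(=O)[C@H](C)CC)[C@H]2[C@@H]1COC(=O)c1ccccc1 | intermediate
32 | 15-O-TBDPS ether of the target | C=C1C(=O)O[C@H]2/C=C(/CO[Si](c3ccccc3)(c3ccccc3)C(C)(C)C)C(=O)CC[C@@](C)(O)C[C@@H](OC(=O)[C@H](C)CC)[C@@H]12 | intermediate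
33 | CNP0130221.1 | C=C1C(=O)O[C@H]2/C=C(/CO)C(=O)CC[C@@](C)(O)C[C@@H](OC(=O)[C@H](C)CC)[C@@H]12 | target

## Step count and least certain steps

Total steps: 21. Longest linear sequence: 16 (steps 6–21, from 10 and 11). The second branch (steps 1–5, from 1 and 4) joins at step 14.

**Step 15 (key step).**
- What may go wrong: two fully substituted carbons (C4, C8) are formed next to quaternary C10, so cycloaddition may be slow. Hydrogen abstraction from the isopropyl groups, photoreduction, or hydrolytic loss of the enol silane could then compete. A crossed mode of addition is the other conceivable failure.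
- Fallback (untethered, relying only on innate polarity): from 9, TESOTf/2,6-lutidine gives the triethylsilyl ether F1, and from 22, TBSOTf/Et3N gives the tert-butyldimethylsilyl enol ether F2. Irradiation of F1 with an excess of F2 at 365 nm should give the head-to-tail adduct F3. Thermolysis as in step 16 gives the bis-silylated cyclodecadienone F4, and Et3N·3HF returns to the route at 27.

**Step 16.**
- What may go wrong: a boat-like pathway could leave C4=C5 trans. C6–C7 could cleave in competition. Silyl migration or loss of benzoate could occur at the temperature required.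
- Fallback (radical, at room temperature): from 25, Et3N·3HF frees the cyclobutanol diol F5. An O8-centred alkoxy radical is then generated by proton-coupled electron transfer (Ir[dF(CF3)ppy]2(dtbbpy)PF6, a phosphate base, 2,4,6-triisopropylbenzenethiol, blue light). It should cleave C5–C8, after which the C5 radical cleaves C4–C9 to give the conjugated alkene and an α-keto radical at C9. The thiol quenches that radical, which returns to the route at 27.

**Step 14.**
- What may go wrong: both triflates may be substituted by 9, the intermediate may be scrambled, enolisation may go towards C7, or benzoate may be lost early under silyl triflate/amine conditions.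
- Fallback (stepwise tether through an isolable hydrosilane): from 22, i-Pr2SiHCl/Et3N gives the enoxy(hydrido)silane F6. NBS converts Si–H into the bromosilane F7, and 9 with Et3N and DMAP then gives 24.

**Step 17.**
- What may go wrong: 27 is at once a tertiary β-hydroxy ketone, a β-acyloxy ketone and a 1,6-diketone. Dehydration, retro-aldol ring opening, E1cB opening of the lactone, epimerisation at C7 and transannular aldolisation are all conceivable.
- Fallback (the ketone is never freed): from 26, the strained trans C8=C9 enol ether is saturated with diimide (potassium azodicarboxylate, AcOH) on its exposed outer face. The seven-atom bridge should keep C7 and C1 cis on the six-membered ring, giving the cyclic silylene acetal F8. Et3N·3HF then returns to the route at 29.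

**Step 18.**
- What may go wrong: facial selectivity may be poor if the macrocycle overrides the chelate. The C3 ketone may suffer competing 1,2-reduction. The lactone may migrate from O6 to the new O8 alkoxide.
- Fallback (aim for the other epimer and invert): from 27, Evans–Saksena reduction with Me4NBH(OAc)3 gives the 1,3-anti 8-epi diol F9. Mitsunobu esterification with 30 (PPh3, DIAD) inverts C8 and returns to the route at 31.

## Further compounds

F1 | step 15 | (4R)-2-(TBDPS-oxymethyl)-4-methyl-4-(triethylsilyloxy)cyclohex-2-en-1-one | O=C1CC[C@@](C)(O[Si](CC)(CC)CC)C=C1CO[Si](c1ccccc1)(c1ccccc1)C(C)(C)C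
F2 | step 15 | tert-butyldimethylsilyl enol ether (C5=C8) of 22 | CC(C)(C)[Si](C)(C)OC1=C[C@@H]2OC(=O)[C@@H](COC(=O)c3ccccc3)[C@H]12
F3 | step 15 | untethered head-to-tail cis-anti-cis photoadduct (10-OTES, 8-OTBS) | O=C1CC[C@@](C)(O[Si](CC)(CC)CC)[C@@H]2[C@@]1(CO[Si](c1ccccc1)(c1ccccc1)C(C)(C)C)[C@@H]3[C@@]2(O[Si](C)(C)C(C)(C)C)[C@@H]4[C@H]3OC(=O)[C@H]4COC(=O)c1ccccc1
F4 | step 15 | (4Z)-cyclodeca-4,8-dien-3-one 6,12-lactone with 8-OTBS enol ether and 10-OTES | O=C1O[C@H]2/C=C(/CO[Si](c3ccccc3)(c3ccccc3)C(C)(C)C)C(=O)CC[C@@](C)(O[Si](CC)(CC)CC)/C=C(O[Si](C)(C)C(C)(C)C)/[C@H]2[C@@H]1COC(=O)c1ccccc1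
F5 | step 16 | desilylated photoadduct (C8 cyclobutanol, C10 carbinol) | O=C1CC[C@@](C)(O)[C@@H]2[C@@]1(CO[Si](c1ccccc1)(c1ccccc1)C(C)(C)C)[C@@H]3[C@@]2(O)[C@@H]4[C@H]3OC(=O)[C@H]4COC(=O)c1ccccc1
F6 | step 14 | diisopropyl(hydrido)silyl enol ether of 22 | CC(C)[SiH](C(C)C)OC1=C[C@@H]2OC(=O)[C@@H](COC(=O)c3ccccc3)[C@H]12
F7 | step 14 | bromo(diisopropyl)silyl enol ether of 22 | CC(C)[Si](Br)(C(C)C)OC1=C[C@@H]2OC(=O)[C@@H](COC(=O)c3ccccc3)[C@H]12
F8 | step 17 | 8,10-O-diisopropylsilylene acetal of 29 | O=C1O[C@H]2/C=C(/CO[Si](c3ccccc3)(c3ccccc3)C(C)(C)C)C(=O)CC[C@@](C)(O[Si]3(C(C)C)C(C)C)C[C@@H](O3)[C@H]2[C@@H]1COC(=O)c1ccccc1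
F9 | step 18 | 8-epi diol (8S,10R) | O=C1O[C@H]2/C=C(/CO[Si](c3ccccc3)(c3ccccc3)C(C)(C)C)C(=O)CC[C@@](C)(O)C[C@H](O)[C@H]2[C@@H]1COC(=O)c1ccccc1
A1 | alternative 1 | open-chain C6 aldehyde / C7=C11 2-(bromomethyl)enoate (15-OTBS) | O=C/C=C(/CO[Si](C)(C)C(C)(C)C)C(=O)CC[C@@](C)(O)C[C@@H](OC(=O)[C@H](C)CC)/C=C(\CBr)C(=O)OC
A2 | alternative 2 | seco-C4/C5 triene (6-vinyl lactone, C4 methylidene ketone, 15-OTBS) | C=C1C(=O)O[C@@H](C=C)[C@H]1[C@H](OC(=O)[C@H](C)CC)C[C@](C)(O)CCC(=O)C(=C)CO[Si](C)(C)C(C)(C)C
A3 | alternative 3 | 13-membered bis-allylic ether (O between C6 and C13; C3 dioxolane; silyl ethers at O8, O10, O12, O15) | O1C/C=C(/CO[Si](C)(C)C(C)(C)C)C2(OCCO2)CC[C@@](C)(O[Si](CC)(CC)CC)C[C@@H](O[Si](CC)(CC)CC)/C=C(\CO[Si](C)(C)C(C)(C)C)C1
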